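**Plan**

- Retrosynthesis: the ring B–ring C ester C(=O)–O bond is cut first, then the ring A–ring B ester C(=O)–O bond; in ring A the C1–CO2H and C6–CH3 bonds are cut together.
- Enabling feature: in ring A the carboxyl-bearing C1 lies between C2–OMe and C6–CH3, so C1 and C6 map onto the two carbons of a 3-methoxybenzyne whose remaining oxygen (the 4-OH of ring A) is carried as a silyl ether.
- Forward: no ring is built. Ring A is dressed on a purchased fluoroarene (aryne, MeLi, CO2) and joined to ring B (benzyl orsellinate). The benzyl ester is hydrogenolysed, ring C (a second benzyl orsellinate) is attached, and the silyl and benzyl groups are removed.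
- Stereochemistry: the target has no stereocentre and no double-bond geometry; only regiochemistry has to be controlled.

Key step: step 2

Assumption: the 2-hydroxyl groups of the orsellinate units are hydrogen-bonded to the neighbouring ester or acid carbonyl and are left unprotected, since only the free 4-hydroxyl is expected to be acylated.

**Route**

Step 1
Reactants: 1 3-fluoro-5-methoxyphenol
Product: 2 1-fluoro-3-methoxy-5-(triisopropylsilyloxy)benzene
Conditions: TIPSCl, imidazole, DMF, 0 °C → rt
Reagents that add atoms: triisopropylsilyl chloride, CC(C)[Si](Cl)(C(C)C)C(C)C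
Why: Standard silylation of a phenol (silyl ether formation) removes the acidic OH before organolithium chemistry and installs a bulky, weakly coordinating group that should not direct metalation to its own ortho positions.

Step 2
Reactants: 2 1-fluoro-3-methoxy-5-(triisopropylsilyloxy)benzene; 3 methyllithium; 4 carbon dioxide
Product: 8 2-methoxy-6-methyl-4-(triisopropylsilyloxy)benzoic acid, via ortho-fluoro aryllithium 5 (not isolated), via 3-methoxy-5-silyloxybenzyne 6 (not isolated), via ortho-methoxy aryllithium 7 (not isolated)
Conditions: s-BuLi (1.0 equiv), THF, −78 °C; cannulate into MeLi (3 equiv), THF, −20 → 0 °C; pour into excess CO2, THF, −78 °C → rt; cold 1 M HCl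
Reagents that add atoms: methyllithium, [Li]C; carbon dioxide, O=C=O
Why: sec-BuLi should remove the one proton flanked by F and OMe (directed ortho-metalation; both groups acidify and coordinate, while the bulky silyl ether does neither) to give 5, which above about −40 °C expels LiF to give aryne 6; MeLi carbolithiates 6 at the aryne carbon remote from OMe and the new aryllithium 7 is carboxylated by CO2. The closest known reaction type is the one-flask sequence of aryne generation from an ortho-lithiated 3-haloanisole, regioselective organolithium addition to the 3-alkoxybenzyne and electrophilic trapping of the resulting 2-alkyl-6-alkoxyphenyllithium. No ring is closed and no stereocentre is formed; the C6–CH3 and C1–CO2H bonds of ring A are made together. Regiocontrol is needed twice: the lithiation site is fixed by the cooperative F/OMe pair, and the direction of MeLi addition by the inductively withdrawing methoxy group, which distorts the aryne so that attack occurs at the distal carbon and the carbanion sits beside OMe, stabilised by induction and lithium coordination, the para silyloxy group having little say. Chemoselectivity is also needed: exactly one equivalent of sec-BuLi and transfer of cold 5 into excess MeLi should suppress sec-butyl adducts and addition of 5 to 6, and quenching into excess CO2 prevents further addition to the carboxylate.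

Step 3
Reactants: 9 orsellinic acid (2,4-dihydroxy-6-methylbenzoic acid)
Product: 10 benzyl orsellinate (benzyl 2,4-dihydroxy-6-methylbenzoate)
Conditions: BnBr, KHCO3, DMF, rt
Reagents that add atoms: benzyl bromide, BrCc1ccccc1
Why: KHCO3 deprotonates only the carboxylic acid, so SN2 O-alkylation of the carboxylate gives the benzyl ester and leaves both phenols free; room temperature avoids decarboxylation of the orsellinic acid.

Step 4
Reactants: 8 2-methoxy-6-methyl-4-(triisopropylsilyloxy)benzoic acid; 10 benzyl orsellinate
Product: 12 benzyl 2-hydroxy-4-{[2-methoxy-6-methyl-4-(triisopropylsilyloxy)benzoyl]oxy}-6-methylbenzoate, via mixed trifluoroacetic anhydride 11 (not isolated)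
Conditions: (CF3CO)2O, toluene, 0 °C → rt; aq. NaHCO3 work-up
Reagents that add atoms: none
Why: Trifluoroacetic anhydride-mediated depside esterification: the hindered, electron-rich acid forms mixed anhydride 11 (an acylium equivalent), which acylates the free 4-OH of 10, while the chelated 2-OH is a poor nucleophile; the aryl silyl ether is expected to tolerate the trifluoroacetic acid released at room temperature.

Step 5
Reactants: 12 benzyl 2-hydroxy-4-{[2-methoxy-6-methyl-4-(triisopropylsilyloxy)benzoyl]oxy}-6-methylbenzoate
Product: 13 2-hydroxy-4-{[2-methoxy-6-methyl-4-(triisopropylsilyloxy)benzoyl]oxy}-6-methylbenzoic acid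
Conditions: H2 (1 atm), Pd/C (10 wt% palladium on carbon), EtOAc, rt
Reagents that add atoms: none
Why: Hydrogenolysis of the benzyl ester over Pd/C frees the ring B carboxyl group; the aryl silyl ether and the aryl ester are inert to these conditions, which is why silicon rather than benzyl protects ring A; heat is avoided because such ortho-hydroxy acids decarboxylate.

Step 6
Reactants: 13 2-hydroxy-4-{[2-methoxy-6-methyl-4-(triisopropylsilyloxy)benzoyl]oxy}-6-methylbenzoic acid; 10 benzyl orsellinate
Product: 15 benzyl 2-hydroxy-4-{[2-hydroxy-4-{[2-methoxy-6-methyl-4-(triisopropylsilyloxy)benzoyl]oxy}-6-methylbenzoyl]oxy}-6-methylbenzoate, via mixed trifluoroacetic anhydride 14 (not isolated)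
Conditions: (CF3CO)2O, toluene, 0 °C → rt; aq. NaHCO3 work-up
Reagents that add atoms: none
Why: The same trifluoroacetic anhydride depside condensation, now with an ortho-hydroxy acid whose chelated 2-OH should not compete, so mixed anhydride 14 acylates the free 4-OH of a second molecule of 10 and completes the tridepside skeleton.

Step 7
Reactants: 15 benzyl 2-hydroxy-4-{[2-hydroxy-4-{[2-methoxy-6-methyl-4-(triisopropylsilyloxy)benzoyl]oxy}-6-methylbenzoyl]oxy}-6-methylbenzoate
Product: 16 benzyl umbilicarate (benzyl 2-hydroxy-4-{[2-hydroxy-4-[(4-hydroxy-2-methoxy-6-methylbenzoyl)oxy]-6-methylbenzoyl]oxy}-6-methylbenzoate)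
Conditions: Bu4NF, AcOH (1:1), THF, 0 °C
Reagents that add atoms: none
Why: Fluoride-induced cleavage of the aryl silyl ether is driven by Si–F bond formation; the acetic acid buffer protonates the phenoxide as it forms, so the two aryl ester links should neither migrate nor cleave.

Step 8
Reactants: 16 benzyl umbilicarate
Product: 17 umbilicaric acid
Conditions: H2 (1 atm), Pd/C (10 wt% palladium on carbon), EtOAc, rt; filtration
Reagents that add atoms: none
Why: Hydrogenolysis of the remaining benzyl ester under neutral conditions releases the ring C carboxylic acid without touching the depside esters or phenols, and the product is obtained by filtration and evaporation without heating.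

**Compound list**

1 | 3-fluoro-5-methoxyphenol | COc1cc(O)cc(F)c1 | starting material
2 | 1-fluoro-3-methoxy-5-(triisopropylsilyloxy)benzene | COc1cc(F)cc(O[Si](C(C)C)(C(C)C)C(C)C)c1 | intermediate
3 | methyllithium | [Li]C | starting material
4 | carbon dioxide | O=C=O | starting material
5 | 2-fluoro-6-methoxy-4-(triisopropylsilyloxy)phenyllithium | [Li]c1c(F)cc(O[Si](C(C)C)(C(C)C)C(C)C)cc1OC | intermediate
6 | 3-methoxy-5-(triisopropylsilyloxy)benzyne | COC1=CC(O[Si](C(C)C)(C(C)C)C(C)C)=CC#C1 | intermediate
7 | 2-methoxy-6-methyl-4-(triisopropylsilyloxy)phenyllithium | [Li]c1c(C)cc(O[Si](C(C)C)(C(C)C)C(C)C)cc1OC | intermediate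
8 | 2-methoxy-6-methyl-4-(triisopropylsilyloxy)benzoic acid | COc1cc(O[Si](C(C)C)(C(C)C)C(C)C)cc(C)c1C(=O)O | intermediate
9 | orsellinic acid | Cc1cc(O)cc(O)c1C(=O)O | starting material
10 | benzyl orsellinate | Cc1cc(O)cc(O)c1C(=O)OCc1ccccc1 | intermediate
11 | 2-methoxy-6-methyl-4-(triisopropylsilyloxy)benzoic trifluoroacetic anhydride | COc1cc(O[Si](C(C)C)(C(C)C)C(C)C)cc(C)c1C(=O)OC(=O)C(F)(F)F | intermediate
12 | benzyl 2-hydroxy-4-{[2-methoxy-6-methyl-4-(triisopropylsilyloxy)benzoyl]oxy}-6-methylbenzoate | COc1cc(O[Si](C(C)C)(C(C)C)C(C)C)cc(C)c1C(=O)Oc1cc(C)c(C(=O)OCc2ccccc2)c(O)c1 | intermediate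
13 | 2-hydroxy-4-{[2-methoxy-6-methyl-4-(triisopropylsilyloxy)benzoyl]oxy}-6-methylbenzoic acid | COc1cc(O[Si](C(C)C)(C(C)C)C(C)C)cc(C)c1C(=O)Oc1cc(C)c(C(=O)O)c(O)c1 | intermediate
14 | mixed trifluoroacetic anhydride of acid 13 | COc1cc(O[Si](C(C)C)(C(C)C)C(C)C)cc(C)c1C(=O)Oc1cc(C)c(C(=O)OC(=O)C(F)(F)F)c(O)c1 | intermediate
15 | benzyl 2-hydroxy-4-{[2-hydroxy-4-{[2-methoxy-6-methyl-4-(triisopropylsilyloxy)benzoyl]oxy}-6-methylbenzoyl]oxy}-6-methylbenzoate | COc1cc(O[Si](C(C)C)(C(C)C)C(C)C)cc(C)c1C(=O)Oc1cc(C)c(C(=O)Oc2cc(C)c(C(=O)OCc3ccccc3)c(O)c2)c(O)c1 | intermediate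
16 | benzyl umbilicarate | COc1cc(O)cc(C)c1C(=O)Oc1cc(C)c(C(=O)Oc2cc(C)c(C(=O)OCc3ccccc3)c(O)c2)c(O)c1 | intermediate
17 | umbilicaric acid | COc1cc(O)cc(C)c1C(=O)Oc1cc(C)c(C(=O)Oc2cc(C)c(C(=O)O)c(O)c2)c(O)c1 | target

**Step count**

Total: 8 steps. Longest linear sequence: 7 steps (steps 1, 2, 4, 5, 6, 7, 8 from 3-fluoro-5-methoxyphenol); step 3 is a one-step branch that supplies rings B and C.

**Steps most likely to fail, with fallbacks**

Step 2. The ortho-fluoro aryllithium may add to the aryne in competition with MeLi (biaryl formation), MeLi may attack silicon during the warm period, or some metalation may occur beside the silyl ether and lead to a regioisomeric acid. The fallback gives up the aryne and builds ring A from the orsellinate skeleton; it sets out from 10 and returns at 8. Silylation of the non-chelated 4-OH of 10 (TIPSCl, imidazole, CH2Cl2) should give benzyl 2-hydroxy-6-methyl-4-(triisopropylsilyloxy)benzoate F1. Methylation of the chelated 2-OH (MeI, K2CO3, acetone, 40 °C) should give benzyl 2-methoxy-6-methyl-4-(triisopropylsilyloxy)benzoate F2. Hydrogenolysis (H2, Pd/C, EtOAc) would then deliver 8.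

Step 6. Activation of the chelated, less electron-rich acid 13 may be sluggish, and during the longer exposure to acid it may self-acylate through its own 2-OH or the existing depside link may scramble. The fallback reverses the order of fragment union, so that only electron-rich acids are activated; it sets out from 10 and returns at 15.
- Benzyl 2-hydroxy-6-methyl-4-(triisopropylsilyloxy)benzoate F1, made from 10 as described for step 2, is hydrogenolysed (H2, Pd/C, EtOAc) to 2-hydroxy-6-methyl-4-(triisopropylsilyloxy)benzoic acid F3.
- F3 is activated with (CF3CO)2O in toluene as 2-hydroxy-6-methyl-4-(triisopropylsilyloxy)benzoic trifluoroacetic anhydride F4 and coupled with a second portion of 10, to give benzyl 2-hydroxy-4-{[2-hydroxy-6-methyl-4-(triisopropylsilyloxy)benzoyl]oxy}-6-methylbenzoate F5.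
- Buffered desilylation (Bu4NF, AcOH, THF) gives benzyl lecanorate F6.
- F6 is acylated at its only non-chelated hydroxyl by acid 8 ((CF3CO)2O, toluene, through the mixed anhydride 11), which gives 15.

Step 4. The trifluoroacetic acid released may strip the silyl ether, or the acylium species may attack the electron-rich ring carbon of 10 (Friedel–Crafts acylation) or the chelated hydroxyl in addition to the free one. The fallback replaces acid-mediated acyl transfer by base-mediated acylation with a preformed acyl chloride; it sets out from 8 and returns at 12. Acid 8 is converted with oxalyl chloride and catalytic DMF in CH2Cl2 into 2-methoxy-6-methyl-4-(triisopropylsilyloxy)benzoyl chloride F7. F7 is then added to 10 with Et3N and catalytic DMAP in CH2Cl2 at 0 °C, where the more acidic, non-chelated 4-OH should be acylated to give 12.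

**Further compounds**

F1 | step 2 | benzyl 2-hydroxy-6-methyl-4-(triisopropylsilyloxy)benzoate | Cc1cc(O[Si](C(C)C)(C(C)C)C(C)C)cc(O)c1C(=O)OCc1ccccc1
F2 | step 2 | benzyl 2-methoxy-6-methyl-4-(triisopropylsilyloxy)benzoate | COc1cc(O[Si](C(C)C)(C(C)C)C(C)C)cc(C)c1C(=O)OCc1ccccc1
F3 | step 6 | 2-hydroxy-6-methyl-4-(triisopropylsilyloxy)benzoic acid | Cc1cc(O[Si](C(C)C)(C(C)C)C(C)C)cc(O)c1C(=O)O
F4 | step 6 | 2-hydroxy-6-methyl-4-(triisopropylsilyloxy)benzoic trifluoroacetic anhydride | Cc1cc(O[Si](C(C)C)(C(C)C)C(C)C)cc(O)c1C(=O)OC(=O)C(F)(F)F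
F5 | step 6 | benzyl 2-hydroxy-4-{[2-hydroxy-6-methyl-4-(triisopropylsilyloxy)benzoyl]oxy}-6-methylbenzoate | Cc1cc(O[Si](C(C)C)(C(C)C)C(C)C)cc(O)c1C(=O)Oc1cc(C)c(C(=O)OCc2ccccc2)c(O)c1
F6 | step 6 | benzyl lecanorate (benzyl 4-[(2,4-dihydroxy-6-methylbenzoyl)oxy]-2-hydroxy-6-methylbenzoate) | Cc1cc(O)cc(O)c1C(=O)Oc1cc(C)c(C(=O)OCc2ccccc2)c(O)c1
F7 | step 4 | 2-methoxy-6-methyl-4-(triisopropylsilyloxy)benzoyl chloride | COc1cc(O[Si](C(C)C)(C(C)C)C(C)C)cc(C)c1C(=O)Cl
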